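**Retrosynthetic overview**
1. Target 11 ⇒ pentol 9 by alcohol-selective O-sulfation (last step); 9 ⇒ bis-guaiacol 7 by double O-demethylation.
2. 7 ⇒ benzylic alcohol 3 + phenethyl alcohol 5, cutting the bond between the diarylmethane CH2 and ring-A carbon C2 (between the chain-bearing C1 and the brominated C3). This is a biomimetic p-quinone-methide cross-coupling of two bromoguaiacol monomers, with all three Br and every oxygen in place and no protecting groups.
3. Enabling feature: the ring-B hydroxyl at C4′, para to the benzylic carbon, opens p-quinone methide 6; the ring-A oxygen at C5, para to C2, makes C2 the nucleophilic carbon, while Br at C3 blocks the phenol-ortho site.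
4. 3 ⇐ 5-bromovanillin 1 (bromination para to OMe, then NaBH4); 5 ⇐ homovanillyl alcohol 4 (ortho-bromination of the phenol).
5. No ring is formed (both benzene rings are bought) and the target has no stereocentre, so no stereocontrol is needed.

Key step: step 4

Assumption: the target is taken as drawn, the free alkyl hydrogen sulfate; it is released from its ammonium salt on an H+ resin and should be kept cold, since alkyl hydrogen sulfates hydrolyse autocatalytically.

**Route**

Step 1
Reactants: 1 5-bromovanillin
Product: 2 5,6-dibromovanillin (2,3-dibromo-4-hydroxy-5-methoxybenzaldehyde)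
Conditions: Br2 (1.2 equiv), Fe powder (cat.), NaOAc, AcOH, rt → 60 °C
Reagents that add atoms: bromine, BrBr
Why: Iron-catalysed electrophilic aromatic bromination should go to the one free carbon that is para to the methoxy group (C6 of the vanillin numbering) rather than to C2, which is only ortho to it.

Step 2
Reactants: 2 5,6-dibromovanillin
Product: 3 (2,3-dibromo-4-hydroxy-5-methoxyphenyl)methanol
Conditions: NaBH4, MeOH–THF, 0 °C; sat. aq. NH4Cl work-up
Reagents that add atoms: none
Why: Borohydride reduction of an aryl aldehyde leaves aryl bromides and the phenol untouched, and the buffered work-up should keep the acid-labile p-hydroxybenzyl alcohol intact.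

Step 3
Reactants: 4 homovanillyl alcohol
Product: 5 2-(3-bromo-4-hydroxy-5-methoxyphenyl)ethanol
Conditions: NBS (1.0 equiv), i-Pr2NH (10 mol%), CH2Cl2, 0 °C
Reagents that add atoms: N-bromosuccinimide, O=C1CCC(=O)N1Br
Why: Amine-catalysed ortho-bromination of a phenol with NBS should deliver bromine to the only free carbon ortho to the hydroxyl (para is blocked by the side chain, the other ortho carbon by OMe), and the primary alcohol is inert at 0 °C.

Step 4
Reactants: 3 (2,3-dibromo-4-hydroxy-5-methoxyphenyl)methanol; 5 2-(3-bromo-4-hydroxy-5-methoxyphenyl)ethanol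
Product: 7 2-[3-bromo-2-[(2,3-dibromo-4-hydroxy-5-methoxyphenyl)methyl]-4-hydroxy-5-methoxyphenyl]ethanol, via p-quinone methide 6 (not isolated)
Conditions: 5 (3 equiv), TsOH·H2O (10 mol%), HFIP, 40 °C, slow addition of 3, Ar; excess 5 recovered
Reagents that add atoms: none
Why: In HFIP with catalytic acid, 3 should lose water to give p-quinone methide 6 (reacting as its O-protonated form, the 4-hydroxybenzyl cation), which is attacked by C2 of 5, and the arenium ion rearomatises by proton loss (Friedel–Crafts benzylation). The closest known reaction type is the acid-promoted dehydrative Friedel–Crafts benzylation of phenols by p-hydroxybenzyl alcohols in fluorinated alcohols, which is also the chemistry of the acid condensation of guaiacyl lignin units at the carbon para to OMe and of the presumed biogenetic union of lanosol-type bromophenol units. No ring is closed and no stereocentre is formed. The step needs site selectivity on 5: C2 is para to the C5 methoxy group, whereas C6 is only ortho to it and is screened by the in-plane O-methyl group turned away from the C4 hydroxyl, the C3 bromine already fills the phenol-ortho position, and the second bromination of 1 at the corresponding carbon in step 1 is the model for this preference. Cross-coupling over self-condensation should be secured by the excess of 5 and the slow addition of 3, whose own ring is deactivated by two bromines and has only one free CH, ortho to OMe. O-Benzylation of the primary alcohol or of a phenol is reversible under these conditions (p-hydroxybenzyl ethers re-ionise), so material should drain into the irreversible C–C product.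

Step 5
Reactants: 7 2-[3-bromo-2-[(2,3-dibromo-4-hydroxy-5-methoxyphenyl)methyl]-4-hydroxy-5-methoxyphenyl]ethanol
Product: 9 3-bromo-4-[(2,3-dibromo-4,5-dihydroxyphenyl)methyl]-5-(2-hydroxyethyl)benzene-1,2-diol, via boron ester 8 (not isolated)
Conditions: BBr3 (6 equiv), CH2Cl2, −78 → 0 °C; ice-water
Reagents that add atoms: none
Why: Lewis-acid cleavage of aryl methyl ethers with BBr3 should remove both O-methyl groups by bromide attack on the boron-complexed methyl, leaving the aryl bromides and the diarylmethane intact, while the primary alcohol is held as its dibromoborate at ≤ 0 °C and returned on hydrolysis.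

Step 6
Reactants: 9 3-bromo-4-[(2,3-dibromo-4,5-dihydroxyphenyl)methyl]-5-(2-hydroxyethyl)benzene-1,2-diol
Product: 11 2-[3-bromo-2-[(2,3-dibromo-4,5-dihydroxyphenyl)methyl]-4,5-dihydroxyphenyl]ethyl hydrogen sulfate, via triethylammonium sulfate salt 10 (not isolated)
Conditions: Et3N·SO3 (1.3 equiv), pyridine, rt; then Dowex 50W (H+), H2O, 0–5 °C; lyophilise
Reagents that add atoms: sulfur trioxide–triethylamine complex, CC[N+](CC)(CC)S(=O)(=O)[O-]
Why: O-Sulfation with an amine–sulfur trioxide complex under non-basic conditions should take the aliphatic primary hydroxyl much faster than the un-ionised, bromine-flanked and hydrogen-bonded catechol hydroxyls (alcohol-over-phenol selectivity known for phenolic diols), and cation exchange then releases the free acid.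

**Compound list**
1 | 5-bromovanillin (3-bromo-4-hydroxy-5-methoxybenzaldehyde) | COc1cc(C=O)cc(Br)c1O | starting material
2 | 5,6-dibromovanillin (2,3-dibromo-4-hydroxy-5-methoxybenzaldehyde) | COc1cc(C=O)c(Br)c(Br)c1O | intermediate
3 | (2,3-dibromo-4-hydroxy-5-methoxyphenyl)methanol | COc1cc(CO)c(Br)c(Br)c1O | intermediate
4 | homovanillyl alcohol, 2-(4-hydroxy-3-methoxyphenyl)ethanol | COc1cc(CCO)ccc1O | starting material
5 | 2-(3-bromo-4-hydroxy-5-methoxyphenyl)ethanol | COc1cc(CCO)cc(Br)c1O | intermediate
6 | 2,3-dibromo-6-methoxy-4-methylidenecyclohexa-2,5-dien-1-one (p-quinone methide) | C=C1C=C(OC)C(=O)C(Br)=C1Br | intermediate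
7 | 2-[3-bromo-2-[(2,3-dibromo-4-hydroxy-5-methoxyphenyl)methyl]-4-hydroxy-5-methoxyphenyl]ethanol | OCCc1cc(OC)c(O)c(Br)c1Cc1cc(OC)c(O)c(Br)c1Br | intermediate
8 | boron ester of 9: both catechols as 2-bromo-1,3,2-benzodioxaboroles, primary alcohol as its dibromoborate | BrB(Br)OCCc1cc2OB(Br)Oc2c(Br)c1Cc1cc2OB(Br)Oc2c(Br)c1Br | intermediate
9 | 3-bromo-4-[(2,3-dibromo-4,5-dihydroxyphenyl)methyl]-5-(2-hydroxyethyl)benzene-1,2-diol | OCCc1cc(O)c(O)c(Br)c1Cc1cc(O)c(O)c(Br)c1Br | intermediate
10 | triethylammonium 2-[3-bromo-2-[(2,3-dibromo-4,5-dihydroxyphenyl)methyl]-4,5-dihydroxyphenyl]ethyl sulfate | CC[NH+](CC)CC.[O-]S(=O)(=O)OCCc1cc(O)c(O)c(Br)c1Cc1cc(O)c(O)c(Br)c1Br | intermediate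
11 | 2-[3-bromo-2-[(2,3-dibromo-4,5-dihydroxyphenyl)methyl]-4,5-dihydroxyphenyl]ethyl hydrogen sulfate | O=S(=O)(O)OCCc1cc(O)c(O)c(Br)c1Cc1cc(O)c(O)c(Br)c1Br | target

**Step count**
Total steps: 6. Longest linear sequence: 5 (steps 1, 2, 4, 5, 6).

**Steps most likely to fail**

Step 4. The substitution at the bromine-flanked C2 of the deactivated arene may be slow, so that the quinone methide is consumed by self-condensation (ipso attack with loss of formaldehyde) or attacks C6 instead. The fallback forms the C–C bond before the ring-A bromine is present. It sets out from 3 and 4: coupling of 3 with unbrominated homovanillyl alcohol 4 (3 equiv, TsOH cat., HFIP, 40 °C) should occur at the unhindered carbon para to OMe, the normal acid-condensation site of a guaiacyl ring, to give 2-[2-[(2,3-dibromo-4-hydroxy-5-methoxyphenyl)methyl]-4-hydroxy-5-methoxyphenyl]ethanol F1. Ortho-bromination of F1 (NBS, cat. i-Pr2NH, CH2Cl2, 0 °C) should then take the only free carbon ortho to a phenolic hydroxyl (the ring-B phenol has both ortho positions filled) and returns to the route at 7.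

Step 6. The sulfating agent may also attack the catechol hydroxyls, giving over-sulfated or aryl-sulfated material. The fallback masks the phenols and sets out from 9. Exhaustive silylation (TBSCl, imidazole, DMF) gives the penta-TBS ether F4. Acidic methanolysis (CSA cat., MeOH–CH2Cl2, 0 °C), which cleaves alkyl silyl ethers much faster than aryl silyl ethers, frees only the primary alcohol to give the tetra-aryl-TBS alcohol F5. Sulfation (SO3·pyridine, pyridine, rt) gives the pyridinium sulfate F6. Fluoride cleavage of the aryl silyl ethers (KF, MeOH, rt), followed by H+ cation exchange, returns to the route at 11.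

Step 5. The primary alcohol may be converted into the alkyl bromide through collapse of its dibromoborate, or the cleavage may stop at a mono-methyl ether. The fallback masks the alcohol as an ester and sets out from 7. Peracetylation (Ac2O, pyridine, DMAP, rt) gives the triacetate F2. BBr3 (CH2Cl2, −78 → −20 °C) cleaves the two methyl ethers while the esters persist, giving the bis-phenol triacetate F3. Acid methanolysis of the three acetates (HCl, MeOH, rt, Ar) returns to the route at 9.

**Further compounds**
F1 | step 4 | 2-[2-[(2,3-dibromo-4-hydroxy-5-methoxyphenyl)methyl]-4-hydroxy-5-methoxyphenyl]ethanol | OCCc1cc(OC)c(O)cc1Cc1cc(OC)c(O)c(Br)c1Br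
F2 | step 5 | 2-[4-acetoxy-2-[(4-acetoxy-2,3-dibromo-5-methoxyphenyl)methyl]-3-bromo-5-methoxyphenyl]ethyl acetate | CC(=O)OCCc1cc(OC)c(OC(C)=O)c(Br)c1Cc1cc(OC)c(OC(C)=O)c(Br)c1Br
F3 | step 5 | 2-[4-acetoxy-2-[(4-acetoxy-2,3-dibromo-5-hydroxyphenyl)methyl]-3-bromo-5-hydroxyphenyl]ethyl acetate | CC(=O)OCCc1cc(O)c(OC(C)=O)c(Br)c1Cc1cc(O)c(OC(C)=O)c(Br)c1Br
F4 | step 6 | penta-TBS ether of 9 (four aryl and one primary alkyl tert-butyldimethylsilyl ethers) | CC(C)(C)[Si](C)(C)OCCc1cc(O[Si](C)(C)C(C)(C)C)c(O[Si](C)(C)C(C)(C)C)c(Br)c1Cc1cc(O[Si](C)(C)C(C)(C)C)c(O[Si](C)(C)C(C)(C)C)c(Br)c1Br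
F5 | step 6 | tetra-aryl-TBS ether of 9 with free primary alcohol | OCCc1cc(O[Si](C)(C)C(C)(C)C)c(O[Si](C)(C)C(C)(C)C)c(Br)c1Cc1cc(O[Si](C)(C)C(C)(C)C)c(O[Si](C)(C)C(C)(C)C)c(Br)c1Br
F6 | step 6 | pyridinium salt of the alkyl sulfate of F5 | c1cc[nH+]cc1.[O-]S(=O)(=O)OCCc1cc(O[Si](C)(C)C(C)(C)C)c(O[Si](C)(C)C(C)(C)C)c(Br)c1Cc1cc(O[Si](C)(C)C(C)(C)C)c(O[Si](C)(C)C(C)(C)C)c(Br)c1Br
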